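## Structural features

The target is a guaiane: a 2-methylcyclopent-2-enone (C1–C5, ketone C3, alkene C4=C5) fused through the C1–C5 bond to a seven-membered carbocycle (C1, C5–C10). The seven-membered ring carries three stereocentres, C7 (2-acetoxypropan-2-yl), C8 (propanoyloxy) and C10 (methyl); the ring-fusion carbon C1 is the fourth. C7 and C8 are adjacent, C10 lies between C9 and C1, and H1, the C10 methyl, the C8 oxygen and the C7 side chain all sit on one face (β), i.e. 1R,7S,8R,10S. Fragile points are the tertiary acetate (ionisation, elimination), the C1–H bond (γ to the enone, and so open to epimerisation or alkene migration through the dienol) and the two different esters, which must not be scrambled. The real difficulty is stereocontrol on a mobile seven-membered ring, above all at C1 and C10, which have no neighbouring heteroatom. The key step uses the fact that a C4-methyl cyclopentenone fused to a seven-membered ring with a one-carbon branch at C10 is the chromophore formed when a 4-methyl cross-conjugated cyclohexadienone with a quaternary C10 is irradiated in acid. C7 and C8 can therefore be set on a six-membered ring, where conformational analysis is dependable, and C7 can come from the chiral pool.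

## Logic of the disconnections

18 ⇒ 17. The two C–H bonds that make C10 a stereocentre (C10–H and one C14–H) are removed. The ring-forming step leaves the C10 methyl on the face opposite to the one required, so the methyl has to be turned over through a trigonal C10. This removes one stereocentre; the forward step must deliver hydrogen to the α face and spare the enone.

17 ⇒ 15. Water is added back across C10=C14, because the tertiary C10 carbinol is the direct product of the ring-forming step. The forward dehydration must go toward C14 and must not take H1, which would give the conjugated dienone.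

15 ⇒ 14. The C1–C5 bond is cut, the C5–C10 bond restored and the C10–O bond removed. This turns the five-seven bicycle into a six-six dienone and traces both C1 and C10 to one quaternary centre. The forward step needs a 4-methyl 1,4-dien-3-one with the C10 methyl trans to the C7 side chain, and an acidic aqueous medium.

14 ⇒ 13. The C1=C2 double bond is saturated. The enone is what an annulation delivers; the forward dehydrogenation must go toward C1–C2 and not C6–C7.

13 ⇒ 12 ⇒ 11. The two acyl C–O bonds are cut, first the tertiary acetate, then the secondary propanoate. A secondary and a tertiary alcohol differ enough in reactivity to be acylated in turn without protecting groups; the forward steps must keep to that order.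

11 ⇒ 10 ⇒ 9. The C8–H bond is exchanged: 8β-carbinol back to ketone, ketone back to 8α-carbinol. The annulation needs the C8 oxygen trans to the side chain (equatorial, out of the way), while the target has it cis. An SN2 inversion beside the tertiary-alkyl-bearing C7 is unattractive, so the inversion is done by oxidation and face-selective reduction. The reduction must choose the saturated ketone over the enone.

9 ⇒ 5 + 6. The C4=C5 and C1–C10 bonds are cut (Robinson retron). This splits the bicycle into a monocyclic ketone and a five-carbon enone; the forward alkylation must place the new bond cis to the side chain so that the methyl ends trans (10-epi series).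

5 ⇒ 3 ⇒ 2. The C–O bond at the carbon γ to the ketone is cut and the enone restored. The oxygen that becomes O8 sits exactly at the vinylogous position; the forward steps need γ-enolisation (not C6) and oxygen delivery anti to the side chain.

2 ⇒ 1. The tertiary C–O bond of the side chain is cut to an isopropenyl group. Hydration is placed first so that no later oxidant meets a second alkene; it must avoid aromatisation.

## Other disconnections considered

Alternative 1: The cut is through C6–C7 and C9–C10, leading back to the dialkylidenecyclopentane A2 and the siloxyvinyldiazoacetate A3. Forward, the Rh2(DOSP)4 antipode that gives the drawn C10 configuration would decompose A3, the carbenoid would cyclopropanate the exocyclic methylene of A2, and the cis-divinylcyclopropane would undergo Cope rearrangement to the cycloheptadiene A1.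
- In its favour: it is convergent and catalytic, and it closes the seven-membered ring while setting the C10 methyl directly in the required sense. On C10 it is better than the chosen plan, which has to turn the methyl over in two extra steps. It needs no photoreactor, so on scale-up it is at least equal.
- Against it here: A1 has the alkene at C1=C5, a C4 stereocentre to be erased, C7 as an sp2 carbon and C8 at the ketone level. C7, C8 and C1 would all have to be set afterwards by substrate control on the flexible seven-membered ring, which is the problem the chosen plan avoids. The enolisable β-keto ester must be turned into the C(CH3)2OAc group, and neither A2 nor A3 is commercial.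
- Comparison: on mechanism the concerted boat Cope step is as predictable as the photorearrangement. On structure it solves one stereocentre of four, against two for the chosen key step. On step economy it should be longer, an estimated 16 to 18 steps against 12.

Alternative 2: The cut is the C8–C9 bond, leading to aldehyde A5, whose cyclopentene would come from 1 by ring contraction. Forward, Me2AlCl would promote a type 2 carbonyl-ene reaction of the C8 aldehyde with the C1 isopropenyl group to give the dienol A4.
- In its favour: C1 is taken straight from the chiral pool and does not depend on transfer from C10. A4 has a free 8α-hydroxyl homoallylic to the C10 methylene, which is ideal for hydroxyl-directed hydrogenation from the α face. On control of C10 it is better than the steric argument of step 12, and it is thermal.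
- Against it here: it needs the ring contraction of 1 and a separate, weakly controlled construction of C7. A seven-membered ene closure is slower than a six-membered one and competes with Prins-type chloride capture. C8 again emerges trans to the side chain, so the same inversion is needed, and C3 and both silyl ethers need later adjustment.
- Comparison: on mechanism a closed ene transition state is as well understood as the photoreaction. On structure it fixes C1 and C8 directly but not C7. On step economy it is worse, an estimated 16 steps or more.

Alternative 3: The cut is a one-carbon excision of C2 (C1–C2 and C2–C3), then the C1–C3 and C4–C5 bonds of cyclobutanone A7, leading to cycloheptene A8 and dichloroketene A9. Forward, diazomethane A10 would expand A7 to the dichlorocyclopentanone A6 by migration of the non-chlorinated carbon.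
- In its favour: the ring expansion is regioselective and reliable, equal to the chosen key step in dependability of the ring-forming event. It annulates the five-membered ring last, onto a ring that already holds C7, C8, C10 and both esters, and the CCl2 group is a known entry to a 2-methylcyclopentenone.
- Against it here: the whole stereochemical problem is pushed into A8, a cycloheptene with three stereocentres and no evident chiral-pool source. The [2+2] step with A9 would meet an alkene whose two carbons differ only remotely, so regio- and facial control are doubtful. A10 is hazardous, and several steps with cuprates and zinc would follow in the presence of two esters.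
- Comparison: on mechanism it is sound. On structure it leaves the hardest part unsolved, and on step economy it is clearly worse.

Key step: step 10

Remarks on the chemistry:
- Eudesmane numbering is used for the decalins and guaiane numbering for the hydroazulenes; β is the face of the C7 side chain.
- Each stereodescriptor of 14, 15 and 18 was checked against the mechanism of the photorearrangement (cis-fused cyclopropane, inversion at C10). The three are mutually consistent, so no structure needed correction.
- Compound 5 is carried as a mixture of C2 epimers, because C2 becomes the quaternary C10 in step 4.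

## Steps

Step 1
Reactants: 1 (R)-(−)-carvone
Product: 2 (5R)-5-(2-hydroxypropan-2-yl)-2-methylcyclohex-2-en-1-one (8-hydroxycarvotanacetone)
Conditions: 50% aq. H2SO4, 0 °C
Reagents that add atoms: water, O
Why: Acid-catalysed Markovnikov hydration: the isopropenyl group is protonated to a tertiary cation that water captures, while the electron-poor enone alkene is not protonated; C5 is not enolisable and keeps its configuration, and the low temperature should suppress aromatisation to carvacrol.

Step 2
Reactants: 2 (5R)-5-(2-hydroxypropan-2-yl)-2-methylcyclohex-2-en-1-one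
Product: 3 trimethyl({(5S)-2-methyl-5-[2-(trimethylsilyloxy)propan-2-yl]cyclohexa-1,3-dien-1-yl}oxy)silane
Conditions: Me3SiCl, NaI, Et3N, MeCN, 0 °C → rt
Reagents that add atoms: chlorotrimethylsilane, C[Si](C)(C)Cl
Why: Silylation under equilibrating conditions (Me3SiI formed in situ, Et3NH+ as proton shuttle) should give the thermodynamic, through-conjugated dienol ether by loss of a C4 proton, as Δ4-3-oxo steroids give 3,5-dienol ethers; the tertiary alcohol is silylated at the same time and C5 is untouched (its descriptor changes only through priorities).

Step 3
Reactants: 3 trimethyl({(5S)-2-methyl-5-[2-(trimethylsilyloxy)propan-2-yl]cyclohexa-1,3-dien-1-yl}oxy)silane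
Product: 5 (4S,5S)-4-hydroxy-5-(2-hydroxypropan-2-yl)-2-methylcyclohexan-1-one, via endoperoxide 4 (not isolated)
Conditions: O2, hν (visible), tetraphenylporphyrin (cat.), CH2Cl2, −78 °C; N2 purge; then H2 (1 atm), Pd/C, EtOAc, 0 °C → rt; then aq. citric acid, MeOH
Reagents that add atoms: dioxygen, O=O
Why: Singlet oxygen should add to the s-cis diene in a [4+2] cycloaddition, which oxygenates C1 and C4 only, from the face opposite the bulky C5 substituent, setting the C4–O bond trans to the side chain; hydrogenolysis of the O–O bond and hydrogenation of the alkene over Pd/C, collapse of the silyl hemiketal and mild acid cleavage of the tertiary silyl ether then give the saturated γ-hydroxy ketone.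

Step 4
Reactants: 5 (4S,5S)-4-hydroxy-5-(2-hydroxypropan-2-yl)-2-methylcyclohexan-1-one, 6 ethyl vinyl ketone
Product: 9 8α,11-dihydroxy-10-epi-eudesm-4-en-3-one, via Michael adduct 7 (not isolated), via ketol 8 (not isolated)
Conditions: KOH (0.2 equiv), EtOH, −10 → 0 °C; then KOH (2 equiv), EtOH, 70 °C
Reagents that add atoms: none
Why: Robinson annulation: the more substituted enolate adds to the enone at C2 by axial attack on the chair that has the C5 side chain and the C4 hydroxyl equatorial, so the new C–C bond is cis and the methyl trans to the side chain (10-epi series, as with dihydrocarvone); aldol closure and base-induced dehydration of the ketol give the 4-en-3-one.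

Step 5
Reactants: 9 8α,11-dihydroxy-10-epi-eudesm-4-en-3-one
Product: 10 11-hydroxy-10-epi-eudesm-4-ene-3,8-dione
Conditions: Dess–Martin periodinane, pyridine, CH2Cl2, 0 °C → rt
Reagents that add atoms: none
Why: Dess–Martin oxidation of the secondary C8 alcohol; the tertiary alcohol cannot be oxidised, and the buffered non-basic medium should spare the β-hydroxy ketone from retro-aldol cleavage and C7 from epimerisation.

Step 6
Reactants: 10 11-hydroxy-10-epi-eudesm-4-ene-3,8-dione
Product: 11 8β,11-dihydroxy-10-epi-eudesm-4-en-3-one
Conditions: LiBH(s-Bu)3 (1.3 equiv), THF, −78 °C; then H2O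
Reagents that add atoms: none
Why: Reduction with a bulky trialkylborohydride: hydride should attack the C8 ketone from the equatorial α face, anti to the vicinal 7β side chain and away from the axial C1 methylene on C10, giving the axial 8β alcohol cis to the side chain; at −78 °C the saturated ketone should react well before the tetrasubstituted conjugated C3 ketone.

Step 7
Reactants: 11 8β,11-dihydroxy-10-epi-eudesm-4-en-3-one
Product: 12 11-hydroxy-8β-propanoyloxy-10-epi-eudesm-4-en-3-one
Conditions: (EtCO)2O, DMAP (cat.), pyridine, CH2Cl2, 0 °C → rt
Reagents that add atoms: propanoic anhydride, CCC(=O)OC(=O)CC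
Why: DMAP-catalysed acylation; the secondary 8β alcohol reacts far faster than the tertiary C11 alcohol, so the propanoate is placed on O8 only, with retention at C8.

Step 8
Reactants: 12 11-hydroxy-8β-propanoyloxy-10-epi-eudesm-4-en-3-one
Product: 13 11-acetoxy-8β-propanoyloxy-10-epi-eudesm-4-en-3-one
Conditions: Ac2O, DMAP (1 equiv), Et3N, CH2Cl2, 40 °C
Reagents that add atoms: acetic anhydride, CC(=O)OC(C)=O
Why: Steglich-type acetylation: the N-acetylpyridinium ion from Ac2O and DMAP is reactive enough to esterify the tertiary alcohol on warming, without a cationic pathway that could eliminate it; the C8 ester, the enone and all stereocentres are untouched.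

Step 9
Reactants: 13 11-acetoxy-8β-propanoyloxy-10-epi-eudesm-4-en-3-one
Product: 14 11-acetoxy-8β-propanoyloxy-10-epi-eudesma-1,4-dien-3-one
Conditions: DDQ, 1,4-dioxane, reflux
Reagents that add atoms: none
Why: DDQ dehydrogenation of a 4-en-3-one under neutral conditions goes through the 2,4-dienol and hydride abstraction from C1, giving the cross-conjugated 1,4-dien-3-one as with Δ4-3-oxo steroids; without strong acid the 4,6-dienone is not expected and the esters are inert.

Step 10
Reactants: 14 11-acetoxy-8β-propanoyloxy-10-epi-eudesma-1,4-dien-3-one
Product: 15 11-acetoxy-10β-hydroxy-8β-propanoyloxy-1βH-guai-4-en-3-one (10α-methyl)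
Conditions: hν (medium-pressure mercury lamp, Pyrex filter), AcOH–H2O (1:1), N2, 15–20 °C, 0.01 M
Reagents that add atoms: water, O
Why: Excitation of the cross-conjugated dienone should bond its two β-carbons C1 and C5 to give a cyclopropyl oxyallyl zwitterion; protonation on oxygen makes it a cyclopropylcarbinyl cation at C4, which opens the C5–C10 bond while water attacks C10 from the rear. This is the santonin to isophotosantonic lactone rearrangement, the standard photochemical route from 4-methylcyclohexa-2,5-dienones with a quaternary C10 to hydroazulenones. The cyclopentenone is closed by the transannular C1–C5 bond (ring A contracts from six to five atoms through the three-membered ring); the seven-membered ring is not cyclised but arises by enlargement of ring B when the shared C5–C10 bond is cleaved. C1 is controlled by the quaternary C10: the cyclopropane must be cis-fused to ring B, so ring A folds toward the C10 methyl and H1 ends on the side of C9, which for the 10α-methyl series means 1β-H. C10 is controlled by the same intermediate, since water enters anti to the departing C5–C10 bond, placing the hydroxyl β and leaving the methyl α. The selectivity needed is opening of C5–C10 and not a 1,4-shift to a lumiketone; the 4-methyl group, which stabilises charge at C4, and the acidic medium secure it, and the high water content favours the carbinol over the C10 acetate. The esters do not absorb through Pyrex and should be stable to cold aqueous acetic acid; if the C8 propanoate carbonyl assists the opening, it would deliver oxygen to the same β face of C10.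

Step 11
Reactants: 15 11-acetoxy-10β-hydroxy-8β-propanoyloxy-1βH-guai-4-en-3-one
Product: 17 11-acetoxy-8β-propanoyloxy-1βH-guaia-4,10(14)-dien-3-one, via chlorosulfite 16 (not isolated)
Conditions: SOCl2, pyridine, −20 → 0 °C
Reagents that add atoms: none
Why: Dehydration of a tertiary alcohol through its chlorosulfite by pyridine-induced anti elimination (E2); H1 is syn to the 10β leaving group and cannot be removed in this mode, so the conjugated 1(10)-ene is avoided, and the accessible methyl hydrogens should give mainly the exocyclic alkene.

Step 12
Reactants: 17 11-acetoxy-8β-propanoyloxy-1βH-guaia-4,10(14)-dien-3-one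
Product: 18 11-acetoxy-8β-propanoyloxy-1βH,10αH-guai-4-en-3-one (target, 1R,7S,8R,10S)
Conditions: H2 (1 atm), RhCl(PPh3)3 (10 mol %), toluene, rt
Reagents that add atoms: none
Why: Homogeneous hydrogenation with RhCl(PPh3)3 reduces the 1,1-disubstituted alkene and leaves the tetrasubstituted enone, with little double-bond migration; allylic strain should keep H1 near the plane of C10=C14, so the ring segment C5–C8 with the β-oriented C7 and C8 substituents covers the β face and hydrogen is delivered from the α face, placing H10 α and the methyl β.

## Compound list

1 | (R)-(−)-carvone | CC1=CC[C@H](CC1=O)C(C)=C | starting material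
2 | (5R)-5-(2-hydroxypropan-2-yl)-2-methylcyclohex-2-en-1-one | CC1=CC[C@H](CC1=O)C(C)(C)O | intermediate
3 | trimethyl({(5S)-2-methyl-5-[2-(trimethylsilyloxy)propan-2-yl]cyclohexa-1,3-dien-1-yl}oxy)silane | CC1=C(O[Si](C)(C)C)C[C@@H](C=C1)C(C)(C)O[Si](C)(C)C | intermediate
4 | 6-methyl-1-(trimethylsilyloxy)-8-[2-(trimethylsilyloxy)propan-2-yl]-2,3-dioxabicyclo[2.2.2]oct-5-ene, peroxide bridge anti to the side chain | CC1=C[C@@H]2OO[C@@]1(O[Si](C)(C)C)C[C@@H]2C(C)(C)O[Si](C)(C)C | intermediate (not isolated)
5 | (4S,5S)-4-hydroxy-5-(2-hydroxypropan-2-yl)-2-methylcyclohexan-1-one, C2 epimers | CC1C[C@H](O)[C@H](CC1=O)C(C)(C)O | intermediate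
6 | ethyl vinyl ketone (pent-1-en-3-one) | CCC(=O)C=C | starting material
7 | (4S,5S)-4-hydroxy-5-(2-hydroxypropan-2-yl)-2-methyl-2-(3-oxopentyl)cyclohexan-1-one, C2 methyl trans to the C5 side chain | CCC(=O)CC[C@@]1(C)C[C@H](O)[C@H](CC1=O)C(C)(C)O | intermediate (not isolated)
8 | 5,8α,11-trihydroxy-10-epi-eudesman-3-one, C4 and C5 not defined | CC1C(=O)CC[C@@]2(C)C[C@H](O)[C@@H](C(C)(C)O)CC12O | intermediate (not isolated)
9 | 8α,11-dihydroxy-10-epi-eudesm-4-en-3-one (7β side chain, 10α-methyl) | CC1=C2C[C@H](C(C)(C)O)[C@@H](O)C[C@]2(C)CCC1=O | intermediate
10 | 11-hydroxy-10-epi-eudesm-4-ene-3,8-dione | CC1=C2C[C@H](C(C)(C)O)C(=O)C[C@]2(C)CCC1=O | intermediate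
11 | 8β,11-dihydroxy-10-epi-eudesm-4-en-3-one | CC1=C2C[C@H](C(C)(C)O)[C@H](O)C[C@]2(C)CCC1=O | intermediate
12 | 11-hydroxy-8β-propanoyloxy-10-epi-eudesm-4-en-3-one | CC1=C2C[C@H](C(C)(C)O)[C@H](OC(=O)CC)C[C@]2(C)CCC1=O | intermediate
13 | 11-acetoxy-8β-propanoyloxy-10-epi-eudesm-4-en-3-one | CC1=C2C[C@H](C(C)(C)OC(C)=O)[C@H](OC(=O)CC)C[C@]2(C)CCC1=O | intermediate
14 | 11-acetoxy-8β-propanoyloxy-10-epi-eudesma-1,4-dien-3-one | CC1=C2C[C@H](C(C)(C)OC(C)=O)[C@H](OC(=O)CC)C[C@]2(C)C=CC1=O | intermediate
15 | 11-acetoxy-10β-hydroxy-8β-propanoyloxy-1βH-guai-4-en-3-one (10α-methyl) | CCC(=O)O[C@@H]1C[C@](C)(O)[C@H]2CC(=O)C(C)=C2C[C@@H]1C(C)(C)OC(C)=O | intermediate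
16 | C10 chlorosulfite of 15 | CCC(=O)O[C@@H]1C[C@](C)(OS(Cl)=O)[C@H]2CC(=O)C(C)=C2C[C@@H]1C(C)(C)OC(C)=O | intermediate (not isolated)
17 | 11-acetoxy-8β-propanoyloxy-1βH-guaia-4,10(14)-dien-3-one | CCC(=O)O[C@@H]1CC(=C)[C@H]2CC(=O)C(C)=C2C[C@@H]1C(C)(C)OC(C)=O | intermediate
18 | 11-acetoxy-8β-propanoyloxy-1βH,10αH-guai-4-en-3-one | CCC(=O)O[C@@H]1C[C@H](C)[C@H]2CC(=O)C(C)=C2C[C@@H]1C(C)(C)OC(C)=O | target

## Step count and least certain steps

Total step count: 12. Longest linear sequence: 12 steps, from 1 to 18 (6 enters in step 4).

Step 10 (key step). Most likely to go wrong is loss of selectivity in the capture at C10 together with over-irradiation. The C8 propanoate carbonyl can take part in the opening through a six-membered acyloxonium ion and transfer the acyl group to O10; acetic acid competes with water; and the product enone absorbs and is photolysed further. The fallback removes the participating ester and postpones propanoylation. It sets out from 11. Silylation of the secondary alcohol (Et3SiCl, imidazole) would give the C8 triethylsilyl ether F1, acetylation as in step 8 the acetate F2, and DDQ the dienone F3. Irradiation of F3 in aqueous acetic acid, which also hydrolyses the triethylsilyl ether, would give the 8β,10β-diol 11-acetate F4. Selective acylation of its secondary alcohol with propanoic anhydride and DMAP comes back to the route at 15.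

Step 12. Poor facial selectivity is the risk: the α preference rests on a conformational argument for a mobile ring, and delivery from the β face would give the C10 epimer. The fallback uses hydroxyl-directed hydrogenation, which needs a free 8α-hydroxyl. It sets out from 9 and comes back at 18.
- t-BuMe2SiCl and imidazole would give the 8α-silyl ether F5.
- Acetylation would give F6, DDQ the dienone F7, irradiation in aqueous acetic acid the carbinol F8, and SOCl2/pyridine the exocyclic alkene F9.
- HF·pyridine would free the homoallylic alcohol F10.
- H2 with [Ir(cod)(PCy3)(py)]PF6 in CH2Cl2, the iridium bound to the 8α-hydroxyl, would deliver hydrogen to the α face of C10 and give F11.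
- Dess–Martin oxidation would give the ketone F12.
- LiBH(s-Bu)3 at −78 °C, attacking anti to the β substituents at C7 and C10, would give the 8β-alcohol F13.
- Propanoic anhydride and DMAP would then give 18.

Step 11. Loss of regiocontrol is the risk: ionisation of the tertiary chlorosulfite would allow loss of H1 or H9 and lead into conjugation, and substitution by chloride may compete. The fallback avoids the alkene. It sets out from 15. Acylation with methyl chlorooxoacetate (DMAP, pyridine) would give the C10 methyl oxalate F14. Bu3SnH and AIBN in toluene at reflux (radical deoxygenation of a tertiary oxalate) would transfer hydrogen to the planar C10 radical from the open α face and come back at 18.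

Step 2. The risk is enolisation toward C6, giving the cross-conjugated silyloxy diene, which cannot lead to 5. The fallback sets out from 2. KOt-Bu in t-BuOH followed by kinetic protonation with aqueous AcOH would give the β,γ-enone F15. mCPBA, attacking anti to the side chain, would give the epoxide F16, and Et3N would open it to the γ-hydroxy enone F17. Hydrogenation over Pd/C comes back at 5.

Step 6. The risk is competing reduction of the C3 enone, or retro-aldol cleavage if the C11 alkoxide forms. The fallback sets out from 9 and inverts C8 by substitution instead of by redox: Mitsunobu reaction with propanoic acid (PPh3, diisopropyl azodicarboxylate, toluene) would give 12 directly, coming back at 12 without a new compound. It is held in reserve because elimination beside the bulky C7 substituent is likely to compete.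

## Further compounds

F1 | step 10 | 11-hydroxy-8β-(triethylsilyloxy)-10-epi-eudesm-4-en-3-one | CC1=C2C[C@H](C(C)(C)O)[C@H](O[Si](CC)(CC)CC)C[C@]2(C)CCC1=O
F2 | step 10 | 11-acetoxy-8β-(triethylsilyloxy)-10-epi-eudesm-4-en-3-one | CC1=C2C[C@H](C(C)(C)OC(C)=O)[C@H](O[Si](CC)(CC)CC)C[C@]2(C)CCC1=O
F3 | step 10 | 11-acetoxy-8β-(triethylsilyloxy)-10-epi-eudesma-1,4-dien-3-one | CC1=C2C[C@H](C(C)(C)OC(C)=O)[C@H](O[Si](CC)(CC)CC)C[C@]2(C)C=CC1=O
F4 | step 10 | 11-acetoxy-8β,10β-dihydroxy-1βH-guai-4-en-3-one | O[C@@H]1C[C@](C)(O)[C@H]2CC(=O)C(C)=C2C[C@@H]1C(C)(C)OC(C)=O
F5 | step 12 | 8α-(tert-butyldimethylsilyloxy)-11-hydroxy-10-epi-eudesm-4-en-3-one | CC1=C2C[C@H](C(C)(C)O)[C@@H](O[Si](C)(C)C(C)(C)C)C[C@]2(C)CCC1=O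
F6 | step 12 | 11-acetoxy-8α-(tert-butyldimethylsilyloxy)-10-epi-eudesm-4-en-3-one | CC1=C2C[C@H](C(C)(C)OC(C)=O)[C@@H](O[Si](C)(C)C(C)(C)C)C[C@]2(C)CCC1=O
F7 | step 12 | 11-acetoxy-8α-(tert-butyldimethylsilyloxy)-10-epi-eudesma-1,4-dien-3-one | CC1=C2C[C@H](C(C)(C)OC(C)=O)[C@@H](O[Si](C)(C)C(C)(C)C)C[C@]2(C)C=CC1=O
F8 | step 12 | 11-acetoxy-8α-(tert-butyldimethylsilyloxy)-10β-hydroxy-1βH-guai-4-en-3-one | CC(C)(C)[Si](C)(C)O[C@H]1C[C@](C)(O)[C@H]2CC(=O)C(C)=C2C[C@@H]1C(C)(C)OC(C)=O
F9 | step 12 | 11-acetoxy-8α-(tert-butyldimethylsilyloxy)-1βH-guaia-4,10(14)-dien-3-one | CC(C)(C)[Si](C)(C)O[C@H]1CC(=C)[C@H]2CC(=O)C(C)=C2C[C@@H]1C(C)(C)OC(C)=O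
F10 | step 12 | 11-acetoxy-8α-hydroxy-1βH-guaia-4,10(14)-dien-3-one | O[C@H]1CC(=C)[C@H]2CC(=O)C(C)=C2C[C@@H]1C(C)(C)OC(C)=O
F11 | step 12 | 11-acetoxy-8α-hydroxy-1βH,10αH-guai-4-en-3-one | O[C@H]1C[C@H](C)[C@H]2CC(=O)C(C)=C2C[C@@H]1C(C)(C)OC(C)=O
F12 | step 12 | 11-acetoxy-1βH,10αH-guai-4-ene-3,8-dione | O=C1C[C@H](C)[C@H]2CC(=O)C(C)=C2C[C@@H]1C(C)(C)OC(C)=O
F13 | step 12 | 11-acetoxy-8β-hydroxy-1βH,10αH-guai-4-en-3-one | O[C@@H]1C[C@H](C)[C@H]2CC(=O)C(C)=C2C[C@@H]1C(C)(C)OC(C)=O
F14 | step 11 | C10 methyl oxalate of 15 | CCC(=O)O[C@@H]1C[C@](C)(OC(=O)C(=O)OC)[C@H]2CC(=O)C(C)=C2C[C@@H]1C(C)(C)OC(C)=O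
F15 | step 2 | (5S)-5-(2-hydroxypropan-2-yl)-2-methylcyclohex-3-en-1-one, C2 epimers | CC1C=C[C@H](CC1=O)C(C)(C)O
F16 | step 2 | 3,4-epoxy-5-(2-hydroxypropan-2-yl)-2-methylcyclohexan-1-one, epoxide trans to the side chain | CC1[C@@H]2O[C@@H]2[C@H](CC1=O)C(C)(C)O
F17 | step 2 | (4S,5S)-4-hydroxy-5-(2-hydroxypropan-2-yl)-2-methylcyclohex-2-en-1-one | CC1=C[C@H](O)[C@H](CC1=O)C(C)(C)O
F0 | step 6 | none | none
A1 | alternative 1 | bicyclic cycloheptadiene with C7 methyl ester, C8 silyl enol ether, C1=C5 alkene and C3 ethylene ketal | COC(=O)C1=C(O[Si](C)(C)C(C)(C)C)C[C@H](C)C2=C(C1)[C@H](C)C3(C2)OCCO3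
A2 | alternative 1 | (E)-7-ethylidene-9-methyl-8-methylidene-1,4-dioxaspiro[4.4]nonane | C=C1[C@H](C)C2(C/C1=C\C)OCCO2
A3 | alternative 1 | methyl 3-(tert-butyldimethylsilyloxy)-2-diazobut-3-enoate | COC(=O)C(=[N+]=[N-])C(=C)O[Si](C)(C)C(C)(C)C
A4 | alternative 2 | guaia-4,10(14)-dien-8α-ol, 3-O-tert-butyldimethylsilyl and 11-O-triethylsilyl ethers | CC1=C2C[C@H](C(C)(C)O[Si](CC)(CC)CC)[C@@H](O)CC(=C)[C@H]2C[C@H]1O[Si](C)(C)C(C)(C)C
A5 | alternative 2 | C8 aldehyde with the C1 isopropenyl cyclopentene (8,9-seco precursor of A4) | CC1=C(C[C@H](C(C)(C)O[Si](CC)(CC)CC)C=O)[C@@H](C(C)=C)C[C@H]1O[Si](C)(C)C(C)(C)C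
A6 | alternative 3 | 4,4-dichloro-3-oxoguaiane 8-propanoate 11-acetate | CCC(=O)O[C@@H]1C[C@H](C)[C@H]2CC(=O)C(Cl)(Cl)[C@H]2C[C@@H]1C(C)(C)OC(C)=O
A7 | alternative 3 | cis-fused α,α-dichlorocyclobutanone on the cycloheptane diester | CCC(=O)O[C@@H]1C[C@H](C)[C@H]2C(=O)C(Cl)(Cl)[C@H]2C[C@@H]1C(C)(C)OC(C)=O
A8 | alternative 3 | cycloheptene diester carrying C7, C8 and C10 | CCC(=O)O[C@@H]1C[C@H](C)C=CC[C@@H]1C(C)(C)OC(C)=O
A9 | alternative 3 | dichloroketene | ClC(Cl)=C=O
A10 | alternative 3 | diazomethane | C=[N+]=[N-]
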